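The numbers in the tables were generated by integration for an exercise; the scatter is artificial.

Which constants does this flask need? For a forecast, two numbers will do, and neither is a rate constant.

| setting | Tuesday's | Saturday's | Sunday's | birch | oak | maple |
|---|---|---|---|---|---|---|
| starting complex | 0.73 M | 0.73 M | 0.73 M | 0.73 M | 0.73 M | 0.73 M |
| incoming ligand | 0.47 M | 0.97 M | 1.3 M | 0.584 M | 1.09 M | 1.46 M |
| leaving ligand | 0.365 M | 0.365 M | 0.365 M | 0.365 M | 0.365 M | 0.365 M |
| remark | run made earlier | run made earlier | run made earlier |  |  |  |
| time |  |  |  | 12 h | 12 h | 12 h |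

| run | time / h | complex with one exchanged / % | complex with two exchanged / % |
|---|---|---|---|
| Tuesday's | 2.50 | 7 | 1 |
| Tuesday's | 5.00 | 12 | 2 |
| Tuesday's | 8.00 | 10 | 1 |
| Tuesday's | 10.0 | 13 | 3 |
| Tuesday's | 12.0 | 13 | 0 |
| Saturday's | 1.00 | 6 | 0 |
| Saturday's | 3.00 | 13 | 1 |
| Saturday's | 6.00 | 17 | 8 |
| Saturday's | 8.00 | 20 | 6 |
| Saturday's | 12.0 | 26 | 7 |
| Sunday's | 1.00 | 6 | 3 |
| Sunday's | 2.00 | 14 | 4 |
| Sunday's | 3.00 | 13 | 2 |
| Sunday's | 6.00 | 19 | 4 |
| Sunday's | 12.0 | 23 | 10 |

(standard deviation of a reading: 2 percentage points)

1. complex with one exchanged at the end, in percent of the starting complex charged, for each flask in turn (birch, oak, maple)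

- the numbers in the tables scatter with a standard deviation of 2 percentage points

What do you assume? Two successive exchanges, each first order in its complex and in [incoming ligand]. Both then run on one clock, the exposure x, which is ln([starting complex] charged / [starting complex] left), whatever [incoming ligand] does on the way.

Read it. I count whatever isn't exchanged as starting complex and take the last readings, at 12.0 h. Dividing x by the charge gives 0.296 M⁻¹ for Tuesday's run, 0.413 M⁻¹ for Saturday's and 0.308 M⁻¹ for Sunday's. Their mean, 0.339 M⁻¹, is the exposure per molar of incoming ligand charged.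

But ligand is consumed, so why should exposure scale with the charge? I don't derive that; I read it. Tuesday's and Sunday's values lie close together at 0.47 M and 1.3 M, and Saturday's, at 0.97 M, stands higher.

And the low end? At small x, the fraction with one exchanged is about x, and two exchanged over one exchanged is about ρx/2, where ρ is the selectivity factor, second exchange against first. Saturday's and Sunday's readings give ρ = 1.80, as a reading.

And beyond the low end? The same two steps, solved whole, give the fraction with one exchanged as (exp(−x) − exp(−ρx))/(ρ − 1). My reckoning: birch 15.0%, oak 22.1%, maple 24.9%.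

The forecast gives 15%, 23% and 25%, in its words: “The curve flattens because the second exchange drains the one-exchanged complex”.

The flasks give 16.3%, 23.2% and 25.9%.

    2 incoming ligand → self-condensation product (k = 4.10 × 10⁻⁴ M⁻¹ min⁻¹)
    complex with one exchanged → side product (k = 2.30 × 10⁻⁴ min⁻¹)
    incoming ligand ⇌ dormant form (K = 0.720, k = 0.0100 min⁻¹)
    starting complex + incoming ligand → leaving ligand + complex with one exchanged (k = 0.00120 M⁻¹ min⁻¹)
    complex with one exchanged + incoming ligand → leaving ligand + complex with two exchanged (k = 0.00170 M⁻¹ min⁻¹)

In oak, the half-life of complex with one exchanged towards side product, 50 h, is longer than the 12 h of the run, and that road has taken 2.64% of the starting complex charged by the end. The exposure per molar, 0.339 M⁻¹ from the earlier runs, comes out of the starting complex left at the end as 0.388 M⁻¹ in oak, with 66% left, and as 0.376 M⁻¹ in maple, with 58% left.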